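**Retrosynthetic overview**
- The plan rests on C8. It is a secondary carbinol carbon bonded directly to C7, the β-carbon of the C7=C11 butenolide (ring B: O–C6–C7=C11–C12). The C7–C8 bond also belongs to the ten-membered carbocycle (ring A: C1–C10), so cutting it as alkenyl metal plus aldehyde opens ring A and leads back to iodide aldehyde 21.
- Ring B, with its C7 iodine, is made in one operation from epoxy aldehyde 13 and diiodoacrylate 16 (iodine–magnesium exchange, C6–C7 addition, lactonisation). Base-mediated tetronate chemistry is avoided because a C6 carbanion would open the oxirane and a C11 enolate would expel the C13 oxygen.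
- The C1–C10–C9–C8 arm comes from neryl acetate by selective ozonolysis, catalytic enantioselective anti-crotylboration (sets C10) and hydroboration. C1 is oxidised to the ketone before the Sharpless epoxidation (sets C4 and C5), so a C1 hydroxyl never faces the oxirane.
- Order of ring formation: oxirane (step 7), ring B (step 11), ring A (step 14). Senecioylation of O8 ends the route.

Key step: step 14

Remark: germacrane numbering of the target is used throughout. The descriptor at C5 (aldehyde 13) and at C6 (C7-halogen and C7-metal compounds) changes only because substituent ranks change, and the spatial arrangement is that of the target.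

**Step 1**
Reactants: 1 neryl acetate
Product: 3 (4Z)-6-acetoxy-4-methylhex-4-enal, via secondary ozonide 2 (not isolated)
Conditions: O3 (1.0 equiv, titrated CH2Cl2 solution), CH2Cl2, −78 °C; then Me2S, −78 °C → rt
Reagents that add atoms: ozone, [O-][O+]=O
Why: Chemoselective ozonolysis (Criegee mechanism), in which one equivalent of ozone consumes the electron-rich isopropylidene alkene ahead of the C4=C5 alkene deactivated by its allylic acetate, and Me2S reduces ozonide 2 to the C1 aldehyde.

**Step 2**
Reactants: 3 (4Z)-6-acetoxy-4-methylhex-4-enal; 4 (E)-crotylboronic acid pinacol ester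
Product: 6 (2Z,6R,7S)-6-hydroxy-3,7-dimethylnona-2,8-dien-1-yl acetate (1R,10S), via pinacol borate 5 (not isolated)
Conditions: 4 (1.2 equiv), (S)-3,3'-bis(2,4,6-triisopropylphenyl)-1,1'-binaphthyl-2,2'-diyl hydrogen phosphate (5 mol %), toluene, −30 °C; aqueous work-up
Reagents that add atoms: (E)-crotylboronic acid pinacol ester 4, C/C=C/CB1OC(C)(C)C(C)(C)O1
Why: Chiral-phosphoric-acid-catalysed crotylboration through a closed Zimmerman–Traxler chair, in which the E-boronate fixes the anti relation of O1 and the C10 methyl group and the (S)-catalyst directs attack to the Si face of the aldehyde, so that 10S is set under catalyst control (an achiral boronate alone could not do this) while no acid-labile oxirane is yet present.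

**Step 3**
Reactants: 6 homoallylic alcohol
Product: 8 (2Z,6R,7S)-6,9-dihydroxy-3,7-dimethylnon-2-en-1-yl acetate, via bis-9-BBN adduct 7 (not isolated)
Conditions: 9-BBN (2.5 equiv), THF, 0 °C → rt; then NaBO3·4H2O, THF–H2O, rt
Reagents that add atoms: sodium perborate, [Na+].[Na+].O[B-]1(O)OO[B-](O)(O)OO1
Why: Brown hydroboration–oxidation, in which 9-BBN adds anti-Markovnikov to the monosubstituted C8=C9 alkene far faster than to the trisubstituted C4=C5 alkene and perborate oxidises the C8–B bond without cleaving the acetate.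

**Step 4**
Reactants: 8 diol
Product: 9 (2Z,6R,7S)-9-(tert-butyldimethylsilyloxy)-6-hydroxy-3,7-dimethylnon-2-en-1-yl acetate
Conditions: TBSCl (1.05 equiv), imidazole, CH2Cl2, 0 °C
Reagents that add atoms: tert-butyldimethylsilyl chloride, CC(C)(C)[Si](C)(C)Cl
Why: Sterically controlled silylation, in which the bulky silyl chloride reacts with the primary C8 hydroxyl well before the secondary, α-branched C1 hydroxyl.

**Step 5**
Reactants: 9 silyl ether alcohol
Product: 10 (2Z,7S)-9-(tert-butyldimethylsilyloxy)-3,7-dimethyl-6-oxonon-2-en-1-yl acetate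
Conditions: Dess–Martin periodinane, pyridine, CH2Cl2, 0 °C → rt
Reagents that add atoms: none
Why: Dess–Martin oxidation under buffered, non-enolising conditions erases the auxiliary C1 carbinol centre and keeps 10S, and it puts the ketone in place before the oxirane so that no 5-exo attack of a C1 hydroxyl on C4 can ever occur.

**Step 6**
Reactants: 10 keto acetate
Product: 11 (3S,7Z)-1-(tert-butyldimethylsilyloxy)-9-hydroxy-3,7-dimethylnon-7-en-4-one
Conditions: K2CO3 (0.2 equiv), MeOH, 0 °C
Reagents that add atoms: none
Why: Base-catalysed transesterification of an unhindered primary allylic acetate is much faster at 0 °C than enolisation of the ketone toward the branched C10 position, so the C6 alcohol is freed with 10S intact.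

**Step 7**
Reactants: 11 (Z)-allylic alcohol
Product: 12 (3S)-1-(tert-butyldimethylsilyloxy)-6-[(2S,3R)-3-(hydroxymethyl)-2-methyloxiran-2-yl]-3-methylhexan-4-one (4S,5R,10S)
Conditions: Ti(OiPr)4 (10 mol %), D-(−)-diethyl tartrate (13 mol %), tBuOOH (2 equiv), 4 Å molecular sieves, CH2Cl2, −20 °C
Reagents that add atoms: tert-butyl hydroperoxide, CC(C)(C)OO
Why: Katsuki–Sharpless asymmetric epoxidation, in which the titanium tartrate complex binds the C6 alcohol and delivers oxygen to one alkene face under reagent control, D-(−)-tartrate giving 4S,5R just as it gives the 2R,3S epoxide from nerol, while the Z geometry becomes the cis relation of C3 and C6.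

**Step 8**
Reactants: 12 epoxy alcohol
Product: 13 (2S,3S)-3-[(4S)-6-(tert-butyldimethylsilyloxy)-4-methyl-3-oxohexyl]-3-methyloxirane-2-carbaldehyde (4S,5S,10S)
Conditions: Dess–Martin periodinane, pyridine, CH2Cl2, 0 °C
Reagents that add atoms: none
Why: Buffered Dess–Martin oxidation converts the primary epoxy alcohol into the epoxy aldehyde without acid or base strong enough to open the oxirane or trigger a Payne rearrangement.

**Step 9**
Reactants: 14 ethyl bromopyruvate
Product: 15 ethyl 3-acetoxy-2-oxopropanoate
Conditions: KOAc (1.1 equiv), acetone, 0 °C → rt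
Reagents that add atoms: potassium acetate, CC(=O)[O-].[K+]
Why: SN2 displacement of an α-bromo ketone by acetate, accelerated by the adjacent carbonyl group, installs the C13 acetate at the outset so that no protecting-group exchange is needed later.

**Step 10**
Reactants: 15 ethyl 3-acetoxy-2-oxopropanoate
Product: 16 ethyl 2-(acetoxymethyl)-3,3-diiodoprop-2-enoate
Conditions: CI4 (1.5 equiv), PPh3 (3 equiv), CH2Cl2, 0 °C → rt
Reagents that add atoms: tetraiodomethane, IC(I)(I)I
Why: Ramirez gem-dihaloolefination, in which PPh3 and CI4 form Ph3P=CI2 and this ylide undergoes a Wittig reaction with the activated ketone carbonyl of the α-keto ester, with no alkene geometry to control because both new substituents are iodine.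

**Step 11**
Reactants: 13 epoxy aldehyde; 16 diiodoacrylate
Product: 19 {(5S)-5-[(2R,3S)-3-((4S)-6-(tert-butyldimethylsilyloxy)-4-methyl-3-oxohexyl)-3-methyloxiran-2-yl]-4-iodo-2-oxo-2,5-dihydrofuran-3-yl}methyl acetate (4S,5R,6S,10S), via magnesium carbenoid 17 (not isolated), via chloromagnesium alkoxide 18 (not isolated)
Conditions: 16 (1.3 equiv), iPrMgCl (1.25 equiv), THF, −78 °C, 20 min; then 13, −78 → −40 °C; AcOH, → rt
Reagents that add atoms: diiodoacrylate 16, CCOC(=O)C(COC(C)=O)=C(I)I
Why: Chelation-directed iodine–magnesium exchange removes only the iodine cis to the ester, the resulting carbenoid 17 adds to the non-enolisable aldehyde faster than to the hindered C1 ketone along a polar Felkin–Anh trajectory anti to the C5–O bond to give the erythro alkoxide 18 (6S here, the arrangement of 6R in the target), and 18 closes onto the cis ester to form ring B with the second iodine left at C7, all without a base able to open the oxirane through C6.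

**Step 12**
Reactants: 19 iodobutenolide silyl ether
Product: 20 {(5S)-5-[(2R,3S)-3-((4S)-6-hydroxy-4-methyl-3-oxohexyl)-3-methyloxiran-2-yl]-4-iodo-2-oxo-2,5-dihydrofuran-3-yl}methyl acetate
Conditions: HF·pyridine, excess pyridine, THF, 0 °C
Reagents that add atoms: none
Why: Fluoride-driven cleavage of the primary silyl ether in a pyridine-buffered medium is too weakly acidic to activate the trisubstituted oxirane toward the hydroxy ketone or its hemiketal and too weakly basic to remove the C6 hydrogen.

**Step 13**
Reactants: 20 hydroxy ketone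
Product: 21 {(5S)-4-iodo-5-[(2R,3S)-3-methyl-3-((4S)-4-methyl-3,6-dioxohexyl)oxiran-2-yl]-2-oxo-2,5-dihydrofuran-3-yl}methyl acetate (seco C7-iodobutenolide C8-aldehyde)
Conditions: Dess–Martin periodinane, pyridine, CH2Cl2, 0 °C; used at once
Reagents that add atoms: none
Why: Dess–Martin oxidation of the open-chain form of the γ-hydroxy ketone gives the γ-keto aldehyde under near-neutral conditions that avoid intramolecular aldol reaction, C10 epimerisation and loss of the C6 hydrogen.

**Step 14**
Reactants: 21 seco C7-iodobutenolide C8-aldehyde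
Product: 23 (4S,5R,6R,8R,10S)-13-acetoxy-4,5-epoxy-8-hydroxy-1-oxogermacr-7(11)-en-12,6-olide, via alkenylchromium dichloride 22 (not isolated)
Conditions: CrCl2 (10 equiv), NiCl2 (0.1 equiv), DMF, rt, syringe-pump addition of 21 (final about 2 mM)
Reagents that add atoms: none
Why: CrCl2 reduces NiCl2 to zerovalent nickel, which adds oxidatively to the electron-poor C7–I bond, and the alkenyl group then passes to trivalent chromium to give 22, a weakly basic and strongly oxophilic nucleophile that attacks the C8 aldehyde. The closest known reaction type is the Nozaki–Hiyama–Kishi macrocyclisation of iodoalkene aldehydes to medium-ring allylic alcohols, and β-iodo enoates are established partners of the intermolecular coupling. Ring A closes in a 10-exo-trig mode (the C8=O bond stays outside the new ring), aided by the cis-oxirane and the flat ring B, which fold C4–C7 and shorten the C7 to C8 distance, and by slow addition at high dilution, which holds back dimerisation. C8 is set in the cyclic transition state: allylic 1,3-strain against the C13 acetoxymethyl group keeps the aldehyde hydrogen in the plane of ring B, the tether holds C9 on the face opposite to C5, and the oxygen therefore ends on the C5 face, which is 8R. The step needs the aldehyde to react ahead of the C1 ketone, lactone, acetate and oxirane, which the low nucleophilicity of alkenylchromium secures, while the non-basic medium spares C10 and the acidic C6 hydrogen. β-Elimination of the C6 oxygen from 22 is excluded because it would place an allene in a five-membered ring.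

**Step 15**
Reactants: 23 8-hydroxy germacranolide; 24 3-methylbut-2-enoic acid
Product: 26 (4S,5R,6R,8R,10S)-13-acetoxy-4,5-epoxy-8-(3-methylbut-2-enoyloxy)-1-oxogermacr-7(11)-en-12,6-olide (target), via mixed anhydride 25 (not isolated)
Conditions: 24, 2,4,6-trichlorobenzoyl chloride, Et3N (1 equiv each), toluene, rt; then 23, 4-(dimethylamino)pyridine, toluene, 0 °C → rt
Reagents that add atoms: 3-methylbut-2-enoic acid 24, CC(C)=CC(=O)O
Why: Yamaguchi esterification, in which 4-(dimethylamino)pyridine attacks the unhindered senecioyl carbonyl of 25 and the acylpyridinium acylates O8 with retention because the C8–O bond is never broken, with no free Et3N left to deconjugate the acyl group or abstract the C6 hydrogen.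

**Compound list**
1 | neryl acetate, (2Z)-3,7-dimethylocta-2,6-dien-1-yl acetate | CC(C)=CCC/C(C)=C\COC(C)=O | starting material
2 | (2Z)-5-(5,5-dimethyl-1,2,4-trioxolan-3-yl)-3-methylpent-2-en-1-yl acetate (secondary ozonide) | CC(=O)OC/C=C(C)\CCC1OOC(C)(C)O1 | intermediate
3 | (4Z)-6-acetoxy-4-methylhex-4-enal | CC(=O)OC/C=C(C)\CCC=O | intermediate
4 | (E)-crotylboronic acid pinacol ester | C/C=C/CB1OC(C)(C)C(C)(C)O1 | starting material
5 | O1-pinacol borate of 6 | CC(=O)OC/C=C(C)\CC[C@@H](OB1OC(C)(C)C(C)(C)O1)[C@@H](C)C=C | intermediate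
6 | (2Z,6R,7S)-6-hydroxy-3,7-dimethylnona-2,8-dien-1-yl acetate | CC(=O)OC/C=C(C)\CC[C@@H](O)[C@@H](C)C=C | intermediate
7 | bis-9-BBN adduct of 6 (C8–B and O1–B) | CC(=O)OC/C=C(C)\CC[C@@H](OB1C2CCCC1CCC2)[C@@H](C)CCB1C2CCCC1CCC2 | intermediate
8 | (2Z,6R,7S)-6,9-dihydroxy-3,7-dimethylnon-2-en-1-yl acetate | CC(=O)OC/C=C(C)\CC[C@@H](O)[C@@H](C)CCO | intermediate
9 | (2Z,6R,7S)-9-(tert-butyldimethylsilyloxy)-6-hydroxy-3,7-dimethylnon-2-en-1-yl acetate | CC(=O)OC/C=C(C)\CC[C@@H](O)[C@@H](C)CCO[Si](C)(C)C(C)(C)C | intermediate
10 | (2Z,7S)-9-(tert-butyldimethylsilyloxy)-3,7-dimethyl-6-oxonon-2-en-1-yl acetate | CC(=O)OC/C=C(C)\CCC(=O)[C@@H](C)CCO[Si](C)(C)C(C)(C)C | intermediate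
11 | (3S,7Z)-1-(tert-butyldimethylsilyloxy)-9-hydroxy-3,7-dimethylnon-7-en-4-one | OC/C=C(C)\CCC(=O)[C@@H](C)CCO[Si](C)(C)C(C)(C)C | intermediate
12 | epoxy alcohol (4S,5R,10S) | OC[C@H]1O[C@@]1(C)CCC(=O)[C@@H](C)CCO[Si](C)(C)C(C)(C)C | intermediate
13 | epoxy aldehyde (4S,5S,10S) | O=C[C@H]1O[C@@]1(C)CCC(=O)[C@@H](C)CCO[Si](C)(C)C(C)(C)C | intermediate
14 | ethyl bromopyruvate | CCOC(=O)C(=O)CBr | starting material
15 | ethyl 3-acetoxy-2-oxopropanoate | CCOC(=O)C(=O)COC(C)=O | intermediate
16 | ethyl 2-(acetoxymethyl)-3,3-diiodoprop-2-enoate | CCOC(=O)C(COC(C)=O)=C(I)I | intermediate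
17 | ethyl 2-(acetoxymethyl)-3-(chloromagnesio)-3-iodoprop-2-enoate, magnesium cis to the ester | CCOC(=O)/C(COC(C)=O)=C(/I)[Mg]Cl | intermediate
18 | chloromagnesium alkoxide of the erythro (6S) adduct | CCOC(=O)/C(COC(C)=O)=C(/I)[C@@H](O[Mg]Cl)[C@H]1O[C@@]1(C)CCC(=O)[C@@H](C)CCO[Si](C)(C)C(C)(C)C | intermediate
19 | C7-iodobutenolide C8 silyl ether (4S,5R,6S,10S) | CC(=O)OCC1=C(I)[C@@H](OC1=O)[C@H]1O[C@@]1(C)CCC(=O)[C@@H](C)CCO[Si](C)(C)C(C)(C)C | intermediate
20 | C7-iodobutenolide C8 alcohol (4S,5R,6S,10S) | CC(=O)OCC1=C(I)[C@@H](OC1=O)[C@H]1O[C@@]1(C)CCC(=O)[C@@H](C)CCO | intermediate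
21 | seco C7-iodobutenolide C8-aldehyde (4S,5R,6S,10S) | CC(=O)OCC1=C(I)[C@@H](OC1=O)[C@H]1O[C@@]1(C)CCC(=O)[C@@H](C)CC=O | intermediate
22 | C7 alkenylchromium dichloride | CC(=O)OCC1=C([Cr](Cl)Cl)[C@@H](OC1=O)[C@H]1O[C@@]1(C)CCC(=O)[C@@H](C)CC=O | intermediate
23 | 8-hydroxy germacranolide (4S,5R,6R,8R,10S) | CC(=O)OCC1=C2[C@@H](OC1=O)[C@H]1O[C@@]1(C)CCC(=O)[C@@H](C)C[C@H]2O | intermediate
24 | 3-methylbut-2-enoic acid | CC(C)=CC(=O)O | starting material
25 | 3-methylbut-2-enoic 2,4,6-trichlorobenzoic anhydride | CC(C)=CC(=O)OC(=O)c1c(Cl)cc(Cl)cc1Cl | intermediate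
26 | CNP0220542.1 (4S,5R,6R,8R,10S) | CC(=O)OCC1=C2[C@@H](OC1=O)[C@H]1O[C@@]1(C)CCC(=O)[C@@H](C)C[C@H]2OC(=O)C=C(C)C | target

Total step count: 15. Longest linear sequence: 13 (steps 1–8 and 11–15, from neryl acetate).

**Steps most likely to fail**

1. **Step 14.** The alkenylchromium may attack the other face of the aldehyde. Protodemetalation or intermolecular coupling may also erode the closure.
 - The fallback sets out from 21.
 - If the closure gives mainly the 8S alcohol F1, this epimer is not acylated with retention. It is esterified with 24 under Mitsunobu conditions (PPh3, diisopropyl azodicarboxylate, toluene, 0 °C).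
 - The carboxylate displaces the activated C8 oxygen with inversion.
 - The fallback comes back to the route at 26 and makes step 15 unnecessary.

2. **Step 11.** Facial selectivity at C6 may be poor, because magnesium chelation between the aldehyde and oxirane oxygens would favour the threo adduct. The carbenoid may also decay before it adds.
 - The fallback sets out from 13.
 - Pinnick oxidation (NaClO2, NaH2PO4, 2-methylbut-2-ene, tBuOH–H2O) gives the epoxy acid F2.
 - 2,2'-Dipyridyl disulfide and PPh3 convert it into the S-2-pyridyl thioester F3.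
 - Acylation of carbenoid 17 with this thioester at −78 °C gives the epoxy ketone F4.
 - Zn(BH4)2 in Et2O at −78 °C, held between the ketone and oxirane oxygens, should reduce the chelated C6 ketone ahead of the C1 ketone to the erythro hydroxy ester F5.
 - This hydroxy ester lactonises on warming, and the fallback comes back to the route at 19.

3. **Step 10.** The bulky ylide Ph3P=CI2 may react sluggishly with the ketone, and the crowded alkene may lose iodine.
 - The fallback sets out from 15.
 - The well-established CBr4/PPh3 variant gives the dibromoacrylate F6.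
 - Bromine–magnesium exchange with iPrMgCl·LiCl at −40 °C gives the bromo carbenoid F7.
 - Addition to 13 gives the alkoxide F8, which closes to the bromobutenolide silyl ether F9.
 - HF·pyridine gives the bromo hydroxy ketone F10, and Dess–Martin oxidation gives the bromo keto aldehyde F11.
 - CrCl2 with a larger share of NiCl2 converts the activated C7–Br bond into the same alkenylchromium.
 - The fallback comes back to the route at 22 and hence 23.

**Further compounds**
F1 | step 14 | 8S epimer of 23 | CC(=O)OCC1=C2[C@@H](OC1=O)[C@H]1O[C@@]1(C)CCC(=O)[C@@H](C)C[C@@H]2O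
F2 | step 11 | epoxy acid (4S,5S,10S) | OC(=O)[C@H]1O[C@@]1(C)CCC(=O)[C@@H](C)CCO[Si](C)(C)C(C)(C)C
F3 | step 11 | S-2-pyridyl thioester of F2 | O=C(Sc1ccccn1)[C@H]1O[C@@]1(C)CCC(=O)[C@@H](C)CCO[Si](C)(C)C(C)(C)C
F4 | step 11 | C6 epoxy ketone, ester cis to C6 | CCOC(=O)/C(COC(C)=O)=C(/I)C(=O)[C@H]1O[C@@]1(C)CCC(=O)[C@@H](C)CCO[Si](C)(C)C(C)(C)C
F5 | step 11 | erythro (6S) hydroxy ester | CCOC(=O)/C(COC(C)=O)=C(/I)[C@@H](O)[C@H]1O[C@@]1(C)CCC(=O)[C@@H](C)CCO[Si](C)(C)C(C)(C)C
F6 | step 10 | ethyl 2-(acetoxymethyl)-3,3-dibromoprop-2-enoate | CCOC(=O)C(COC(C)=O)=C(Br)Br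
F7 | step 10 | bromo carbenoid, magnesium cis to the ester | CCOC(=O)/C(COC(C)=O)=C(/Br)[Mg]Cl
F8 | step 10 | chloromagnesium alkoxide of the bromo adduct | CCOC(=O)/C(COC(C)=O)=C(/Br)[C@@H](O[Mg]Cl)[C@H]1O[C@@]1(C)CCC(=O)[C@@H](C)CCO[Si](C)(C)C(C)(C)C
F9 | step 10 | C7-bromobutenolide C8 silyl ether | CC(=O)OCC1=C(Br)[C@@H](OC1=O)[C@H]1O[C@@]1(C)CCC(=O)[C@@H](C)CCO[Si](C)(C)C(C)(C)C
F10 | step 10 | C7-bromobutenolide C8 alcohol | CC(=O)OCC1=C(Br)[C@@H](OC1=O)[C@H]1O[C@@]1(C)CCC(=O)[C@@H](C)CCO
F11 | step 10 | C7-bromobutenolide C8 aldehyde | CC(=O)OCC1=C(Br)[C@@H](OC1=O)[C@H]1O[C@@]1(C)CCC(=O)[C@@H](C)CC=O
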